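(Its constants stand for no real mixture; the run is a simulation.)

The reagent balance came first: the 1.42 M of reagent charged, less than the charge of either substrate, always equals [reagent] + [second product] + [free target] + [idle adduct], which makes reagent the limiting reagent by charge.

in all of them: starting material 1.5 M; reagent 1.42 M; second substrate 1.50 M; time 50 s

|  | temperature | remark |
|---|---|---|
| cedar | 50 °C |  |
| birch | 25 °C |  |
| alder | 75 °C |  |
| maple |  | at 25 °C until 10 s, from then on at 75 °C |

1. the flask with the highest amount of target, in percent of the starting material charged ("all alike" if they lie within 1.5 percentage points) (cedar / birch / alder / maple / all alike)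
2. final target, as a percentage of the starting material charged, in cedar
3. final target, as a percentage of the starting material charged, in birch
4. final target, as a percentage of the starting material charged, in alder
5. final target, as a percentage of the starting material charged, in maple

- amounts and yields of target count idle adduct too
- the constants hold at 25 °C; other temperatures follow from the activation energies and enthalpies

    second substrate + reagent ⇌ second product (K1 = 1.5 /M, k1 = 0.0026 /M/s, Ea1 = 54.0 kJ/mol, ΔH1 = −45.0 kJ/mol)
    starting material + reagent ⇌ target (K2 = 0.32 /M, k2 = 0.0072 /M/s, Ea2 = 50.0 kJ/mol, ΔH2 = −61.0 kJ/mol)
    second substrate + target ⇌ idle adduct, settled at all times (K3 = 1.7 /M, ΔH3 = −11.0 kJ/mol)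
    (constants at 25 °C)

I wrote Kt for the step to target, Kq for the step to second product and Ka for the idle adduct. With these steps at balance, target in both forms per free starting material is Kt[reagent](1 + Ka[second substrate]), so I asked how well each input had to be known for the hot end of alder and maple. At 75 °C, Kt is 0.00934 /M, a factor 0.0292 on its value at 25 °C. Raising that factor to the ratios of the enthalpies gave Kq = 0.111 /M and Ka = 0.899 /M.

The rate constants and the time dropped out at that temperature. The reverse time of the step to second product was 1.86 s and that of the step to target 0.0716 s, both far shorter than the 40.0 s maple spent hot.

Kq acted through the balance. Setting target aside and linearising gave second product 0.178 M, which left [reagent] = 1.24 M and [second substrate] = 1.32 M. An error in Kq therefore reached the result with weight 0.164, an error in Ka with weight 0.543, and an error in Kt with weight 1. Kt had to be known best.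

Then came the number: 0.0254, the holding ratio, meaning target in both forms per free starting material at balance. Dividing it by 1 plus itself gave 2.48 % for alder and 2.48 % for maple.

Birch was different, because 92.6 s for 1/(rate constant × charge) exceeded its 50 s. Its balance gave a bound instead: [reagent] cannot exceed the starting material left, so birch stayed below 35.1 %. For cedar I took the geometric mean of the birch bound and the hot share as a plain interpolation. My ranking, which scored birch by that upper bound and so was an estimate, put first: birch.

The forecast also named birch, with 9.3 % for cedar, 26.7 % for birch, 2.4 % for alder and 2.4 % for maple, and it said “Birch is kinetic”. My alder share stood above its figure.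

The simulation gave birch first, with cedar 9.32 %, birch 26.6 %, alder 2.40 % and maple 2.40 %. Maple held 8.80 % of target at the change, 10.0 s, and 2.40 % at 25.0 s. For a neighbour of maple charged with 2.4 M of reagent, the same reckoning gave second product 0.278 M, a holding ratio of 0.0416 and a share of 3.99 %. That neighbour stood at 3.85 % after 50.0 s.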